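**Plan**

1. Retrosynthesis: ring B is first simplified (C8=CH2 from C8=O, 7-OH from the C7 enolate) and ring A likewise (C4(CH3)(CH2OAc) from C4=O). Then the ring bonds C5–C10 and C6–C7 are cut together, and the acyclic triene is cut at C10–C20 (cross-coupling), C9–C11 (alkylation) and C1–C2 (aldol).
2. Enabling feature: ring B holds the four-carbon unit C7–C8–C9–C10, which is a 2-oxygenated butadiene once the C8 exo-methylene is read as a ketone (enol ether). It faces the two-carbon unit C5–C6, an enone double bond once quaternary C4 is read as a ketone. The chain C1–C4 of ring A tethers the two and carries the C2 carbinol.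
3. Forward: side-chain iodide 7 and β-keto ester 14 are joined at C9–C11, and the tetrasubstituted C9=C10 alkene is fixed through an (E)-enol tosylate. Rings A and B then form together in one intramolecular Diels–Alder step; C4 is made quaternary next and ring B is finished last.
4. Stereochemistry: C2 comes from a catalytic enantioselective aldol. C10 is relayed from C2 in the cycloaddition (chair tether, C2–OSi equatorial, C20 axial). C5 and C9 are set by epimerisation and axial protonation, C4 by equatorial methylation anti to C20, C7 by axial enolate hydroxylation, and 13Z by trans-hydroalumination of but-2-yn-1-ol.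
5. Helpers removed later: the C8 methoxy group (masked ketone), the C4 carbonyl (activator, converted into the quaternary centre), and the TES, TIPS and trityl groups.

Key step: step 14

Remark: positions are given in labdane numbering for all intermediates (decalin C1–C10, side chain C11–C16, C17 exo-methylene, C18/C19 on C4, C20 on C10).
Remark: racemic ethyl 3-hydroxypent-4-enoate is assumed; its carbinol carbon (the future C4) stays an uncontrolled centre in 9–19, is left unspecified in their SMILES, and becomes the ketone carbon in step 14.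
Remark: in step 7 the BINOL enantiomer is the one that delivers (5S)-13; catalyst control is assumed to override the remote silyloxy centre.

Step 1
Reactants: 1 but-2-yn-1-ol
Product: 3 (Z)-3-iodobut-2-en-1-ol, via alkenylaluminate 2 (not isolated)
Conditions: Red-Al, THF, 0 °C to rt; then I2, THF, −78 °C
Reagents that add atoms: iodine, II
Why: Hydroxyl-directed trans-hydroalumination of the propargylic alcohol places aluminium on C3 cis to the CH2O group (cyclic alkoxyaluminate), and iodinolysis with retention should give the (Z)-vinyl iodide that fixes the 13Z geometry.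

Step 2
Reactants: 3 (Z)-3-iodobut-2-en-1-ol
Product: 4 (Z)-3-iodobut-2-enyl trityl ether
Conditions: TrCl, Et3N, DMAP (cat.), CH2Cl2, rt
Reagents that add atoms: trityl chloride, ClC(c1ccccc1)(c1ccccc1)c1ccccc1
Why: Tritylation of the primary allylic alcohol (SN1-type etherification) should give a base-stable, acid-labile ether that can later be removed together with the enol ether.

Step 3
Reactants: 4 (Z)-3-iodobut-2-enyl trityl ether
Product: 6 (Z)-3-methyl-5-(trityloxy)pent-3-en-1-ol, via alkenyllithium 5 (not isolated)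
Conditions: t-BuLi (2.1 equiv), Et2O, −78 °C; then oxirane, −78 °C to rt
Reagents that add atoms: oxirane, C1CO1
Why: Iodine–lithium exchange with retention of alkene geometry followed by epoxide opening of oxirane by the alkenyllithium should give the homoallylic alcohol.

Step 4
Reactants: 6 (Z)-3-methyl-5-(trityloxy)pent-3-en-1-ol
Product: 7 (Z)-5-iodo-3-methylpent-2-enyl trityl ether
Conditions: I2, PPh3, imidazole, CH2Cl2, 0 °C
Reagents that add atoms: iodine, II
Why: Appel-type iodination converts the primary alcohol into the alkylating agent by SN2 displacement of the oxyphosphonium group.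

Step 5
Reactants: 8 ethyl 3-hydroxypent-4-enoate
Product: 9 ethyl 3-(triethylsilyloxy)pent-4-enoate
Conditions: TESCl, imidazole, CH2Cl2, 0 °C
Reagents that add atoms: chlorotriethylsilane, CC[Si](Cl)(CC)CC
Why: Silylation of the secondary allylic alcohol masks the future C4 carbinol as a fluoride-labile ether.

Step 6
Reactants: 9 ethyl 3-(triethylsilyloxy)pent-4-enoate
Product: 10 3-(triethylsilyloxy)pent-4-enal
Conditions: DIBAL-H, CH2Cl2, −78 °C
Reagents that add atoms: none
Why: Partial reduction of the ester with DIBAL-H at low temperature via the stable tetrahedral aluminate should stop at the aldehyde.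

Step 7
Reactants: 10 3-(triethylsilyloxy)pent-4-enal; 11 1-methoxy-1,3-bis(trimethylsilyloxy)buta-1,3-diene
Product: 13 methyl (5S)-5-hydroxy-3-oxo-7-(triethylsilyloxy)non-8-enoate, via silyl ketene acetal 12 (not isolated)
Conditions: Ti(OiPr)4 (10 mol%), BINOL (10 mol%), THF, −78 °C to rt; then aq. citric acid, THF, 0 °C
Reagents that add atoms: none
Why: The catalytic enantioselective vinylogous Mukaiyama aldol addition of the bis-silyl dienolate under Ti(IV)–BINOLate control sets the carbinol centre (the future C2) by catalyst-dictated facial attack on the aldehyde, and mild acid unmasks the β-keto ester.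

Step 8
Reactants: 13 methyl (5S)-5-hydroxy-3-oxo-7-(triethylsilyloxy)non-8-enoate
Product: 14 methyl (5S)-3-oxo-7-(triethylsilyloxy)-5-(triisopropylsilyloxy)non-8-enoate
Conditions: TIPSOTf, 2,6-lutidine, CH2Cl2, −78 to 0 °C
Reagents that add atoms: triisopropylsilyl triflate, CC(C)[Si](OS(=O)(=O)C(F)(F)F)(C(C)C)C(C)C
Why: Silylation of the secondary alcohol gives a bulky, robust ether that later serves as the equatorial control element in the cycloaddition and survives fluoride removal of the TES group.

Step 9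
Reactants: 14 methyl (5S)-3-oxo-7-(triethylsilyloxy)-5-(triisopropylsilyloxy)non-8-enoate; 7 (Z)-5-iodo-3-methylpent-2-enyl trityl ether
Product: 15 methyl (5S)-2-[(3Z)-3-methyl-5-(trityloxy)pent-3-enyl]-3-oxo-7-(triethylsilyloxy)-5-(triisopropylsilyloxy)non-8-enoate
Conditions: K2CO3, DMF, 40 °C
Reagents that add atoms: none
Why: C-Alkylation of the doubly stabilised β-keto ester enolate (acetoacetic ester alkylation) with the primary iodide installs the complete side chain at the future C9.

Step 10
Reactants: 15 alkylated β-keto ester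
Product: 16 methyl (2E,5S)-2-[(3Z)-3-methyl-5-(trityloxy)pent-3-enyl]-3-(tosyloxy)-7-(triethylsilyloxy)-5-(triisopropylsilyloxy)nona-2,8-dienoate
Conditions: TsCl, N-methylimidazole, Et3N, toluene, 0 °C
Reagents that add atoms: tosyl chloride, Cc1ccc(S(Cl)(=O)=O)cc1
Why: O-Sulfonylation of the non-chelated, amine-generated enolate with the TsCl–N-methylimidazole sulfonylammonium reagent should give the (E)-enol tosylate (tosylate trans to the ester), which places the tether cis to the ester carbon on the future C9=C10 bond.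

Step 11
Reactants: 16 (E)-enol tosylate
Product: 17 methyl (2Z,5R)-3-methyl-2-[(3Z)-3-methyl-5-(trityloxy)pent-3-enyl]-7-(triethylsilyloxy)-5-(triisopropylsilyloxy)nona-2,8-dienoate
Conditions: MeZnCl, Pd(dppf)Cl2 (5 mol%), THF, 50 °C
Reagents that add atoms: methylzinc chloride, C[Zn]Cl
Why: Stereoretentive Negishi cross-coupling of the electron-poor enol tosylate with methylzinc chloride introduces C20 and should give the tetrasubstituted enoate with the tether still cis to the ester.

Step 12
Reactants: 17 tetrasubstituted (Z)-enoate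
Product: 18 (5R,7Z)-9-methoxy-7-methyl-8-[(3Z)-3-methyl-5-(trityloxy)pent-3-enyl]-3-(triethylsilyloxy)-5-(triisopropylsilyloxy)deca-1,7,9-triene
Conditions: Cp2TiMe2, toluene/THF, 70 °C, dark
Reagents that add atoms: dimethyltitanocene (Petasis reagent), [CH3-].[CH3-].[Ti+4].c1cc[cH-]c1.c1cc[cH-]c1
Why: Petasis methylenation of the ester carbonyl (titanium methylidene, oxatitanacyclobutane) converts the enoate into the 2-methoxy-1,3-diene without disturbing the tetrasubstituted alkene geometry.

Step 13
Reactants: 18 methoxydiene TES ether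
Product: 19 (5R,7Z)-9-methoxy-7-methyl-8-[(3Z)-3-methyl-5-(trityloxy)pent-3-enyl]-5-(triisopropylsilyloxy)deca-1,7,9-trien-3-ol
Conditions: TBAF, THF, 0 °C
Reagents that add atoms: none
Why: Fluoride should cleave the less hindered triethylsilyl ether selectively in the presence of the triisopropylsilyl ether, and the basic medium spares the acid-labile methoxydiene and trityl ether.

Step 14
Reactants: 19 allylic alcohol
Product: 21 cis-fused cycloadduct 8-methoxy-2α-(triisopropylsilyloxy)-15-(trityloxy)-17,18,19-trinor-5β-labda-8,13Z-dien-4-one, via trienone 20 (not isolated)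
Conditions: Dess–Martin periodinane, pyridine, CH2Cl2, 0 °C to rt; then toluene (dilute), BHT, 70 °C
Reagents that add atoms: none
Why: Oxidation unmasks the vinyl ketone, and the C4-carbonyl-activated C5=C6 dienophile then adds to the 2-methoxy diene C7=C8–C9=C10 in a thermal, normal-demand type 1 intramolecular Diels–Alder reaction (suprafacial [4+2], nucleophilic C7 to the enone β-carbon C6), forming C6–C7 and C5–C10 in one operation. The closest precedent is the intramolecular Diels–Alder reaction of 1,7,9-decatrien-3-ones and of (Z)-dienes. Ring B closes as the cycloaddition ring and ring A as the six-membered ring spanned by the four-atom tether C1–C4 (fused mode). Because the tether is cis to C8 on the C9=C10 bond, only the cis-fused, exo-ketone transition state is geometrically accessible, and in it ring A is a chair with the C20 methyl axial. The C2 silyloxy group must then lie equatorial to avoid a 1,3-diaxial clash with that methyl, so the C2 stereocentre fixes the new quaternary C10 (C2–O trans to C20), while C5 arises cis (5β-H) and is corrected in step 15. The step needs diene-face selectivity, secured by the C2/C20 interaction, and suppression of [1,5]-hydrogen shift and enone oligomerisation, secured by the low temperature that enone activation and the electron-rich diene allow.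

Step 15
Reactants: 21 cis-fused cycloadduct
Product: 22 trans-fused ketone 8-methoxy-2α-(triisopropylsilyloxy)-15-(trityloxy)-17,18,19-trinor-labda-8,13Z-dien-4-one (5α-H)
Conditions: DBU, toluene, rt
Reagents that add atoms: none
Why: Base-mediated epimerisation α to the C4 ketone through the C4–C5 enolate should convert the cis-fused adduct into the more stable trans-fused decalone, while the equatorial C2 silyloxy group is poorly aligned for β-elimination.

Step 16
Reactants: 22 trans-fused ketone
Product: 23 8-methoxy-2α-(triisopropylsilyloxy)-15-(trityloxy)-17,18-dinor-labda-8,13Z-diene-19-nitrile (C4 epimers)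
Conditions: TosMIC, t-BuOK, DME/t-BuOH, 0 to 35 °C
Reagents that add atoms: tosylmethyl isocyanide, Cc1ccc(cc1)S(=O)(=O)C[N+]#[C-]
Why: The van Leusen reductive cyanation converts the C4 ketone directly into the one-carbon-homologated nitrile (C19), the new C4–H centre being inconsequential.

Step 17
Reactants: 23 C4 nitrile
Product: 25 4α-methyl-4β-cyano compound 8-methoxy-2α-(triisopropylsilyloxy)-15-(trityloxy)-17-nor-labda-8,13Z-diene-19-nitrile, via lithiated nitrile 24 (not isolated)
Conditions: LDA, THF, −78 to 0 °C; then MeI, −78 °C to rt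
Reagents that add atoms: iodomethane, CI
Why: Deprotonation gives the planar nitrile anion, which should be methylated from the equatorial α face away from the axial C20 methyl, setting quaternary C4 with the nitrile axial (β, C19) and the new methyl (C18) α.

Step 18
Reactants: 25 quaternary nitrile
Product: 27 8-methoxy-2α-(triisopropylsilyloxy)-15-(trityloxy)-17-nor-labda-8,13Z-dien-19-ol, via aldehyde 26 (not isolated)
Conditions: DIBAL-H, toluene, −78 to 0 °C, pH 5 buffer work-up; then NaBH4, MeOH, 0 °C
Reagents that add atoms: water, O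
Why: DIBAL-H reduces the nitrile to the N-aluminio imine, buffered hydrolysis gives the neopentyl aldehyde, and borohydride reduction of the carbonyl gives the C19 alcohol with the enol ether intact.

Step 19
Reactants: 27 C19 alcohol
Product: 28 15,19-dihydroxy-2α-(triisopropylsilyloxy)-17-nor-labd-13Z-en-8-one
Conditions: 1 M aq. HCl, THF, rt
Reagents that add atoms: water, O
Why: Aqueous acid hydrolyses the enol ether to the C8 ketone with axial α-face protonation at C9, which places the side chain equatorial (also the thermodynamic epimer), and removes the trityl group by SN1 ionisation.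

Step 20
Reactants: 28 keto diol
Product: 29 15,19-diacetoxy-2α-(triisopropylsilyloxy)-17-nor-labd-13Z-en-8-one
Conditions: Ac2O, pyridine, DMAP (cat.), CH2Cl2, rt
Reagents that add atoms: acetic anhydride, CC(=O)OC(C)=O
Why: DMAP-catalysed acylation esterifies both primary alcohols, the two secondary oxygens being absent (C7) or silylated (C2) at this stage.

Step 21
Reactants: 29 keto diacetate
Product: 31 15,19-diacetoxy-7α-hydroxy-2α-(triisopropylsilyloxy)-17-nor-labd-13Z-en-8-one, via sodium enolate 30 (not isolated)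
Conditions: NaHMDS (1.1 equiv), THF, −78 °C; then 2-(phenylsulfonyl)-3-phenyloxaziridine, −78 °C
Reagents that add atoms: 2-(phenylsulfonyl)-3-phenyloxaziridine, O=S(=O)(N1OC1c1ccccc1)c1ccccc1
Why: Kinetic deprotonation at the less hindered C7 methylene (ketone far more acidic than the acetates) and Davis hydroxylation of the enolate from the axial α face should give the 7α-alcohol.

Step 22
Reactants: 31 α-hydroxy ketone
Product: 32 15,19-diacetoxy-2α-(triisopropylsilyloxy)-labda-8(17),13Z-dien-7α-ol
Conditions: Zn, CH2Br2, TiCl4 (pre-formed Lombardo reagent), CH2Cl2/THF, 0 °C to rt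
Reagents that add atoms: dibromomethane, BrCBr
Why: Lombardo methylenation is non-basic, tolerates esters and free hydroxyl groups, and should convert the hindered, enolisable C8 ketone into the exocyclic methylene without epimerising C7 or C9.

Step 23
Reactants: 32 silyl ether of the target
Product: 33 15,19-diacetoxy-labda-8(17),13Z-diene-2α,7α-diol (target)
Conditions: HF·pyridine, pyridine, THF, rt
Reagents that add atoms: none
Why: Fluoride-mediated cleavage of the triisopropylsilyl ether under buffered conditions should leave the acetates, the allylic alcohol and both alkenes untouched.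

**Compound list**

1 | but-2-yn-1-ol | CC#CCO | starting material
2 | sodium cyclic alkoxy(alkenyl)aluminate of 1 (Al on C3, cis to CH2O) | C/C1=C/CO[Al-]1(OCCOC)OCCOC.[Na+] | intermediate
3 | (Z)-3-iodobut-2-en-1-ol | C/C(I)=C/CO | intermediate
4 | (Z)-3-iodobut-2-enyl trityl ether | C/C(I)=C/COC(c1ccccc1)(c1ccccc1)c1ccccc1 | intermediate
5 | 2-lithio-4-(trityloxy)but-2-ene (Li cis to CH2OTr) | C/C([Li])=C/COC(c1ccccc1)(c1ccccc1)c1ccccc1 | intermediate
6 | (Z)-3-methyl-5-(trityloxy)pent-3-en-1-ol | OCC/C(C)=C\COC(c1ccccc1)(c1ccccc1)c1ccccc1 | intermediate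
7 | (Z)-5-iodo-3-methylpent-2-enyl trityl ether | ICC/C(C)=C\COC(c1ccccc1)(c1ccccc1)c1ccccc1 | intermediate
8 | ethyl 3-hydroxypent-4-enoate (racemic) | C=CC(O)CC(=O)OCC | starting material
9 | ethyl 3-(triethylsilyloxy)pent-4-enoate | C=CC(O[Si](CC)(CC)CC)CC(=O)OCC | intermediate
10 | 3-(triethylsilyloxy)pent-4-enal | C=CC(O[Si](CC)(CC)CC)CC=O | intermediate
11 | 1-methoxy-1,3-bis(trimethylsilyloxy)buta-1,3-diene | COC(O[Si](C)(C)C)=CC(=C)O[Si](C)(C)C | starting material
12 | O-silylated aldol adduct (silyl ketene acetal of 13, 5-OTMS) | C=CC(O[Si](CC)(CC)CC)C[C@H](O[Si](C)(C)C)CC(=O)C=C(OC)O[Si](C)(C)C | intermediate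
13 | methyl (5S)-5-hydroxy-3-oxo-7-(triethylsilyloxy)non-8-enoate | C=CC(O[Si](CC)(CC)CC)C[C@H](O)CC(=O)CC(=O)OC | intermediate
14 | methyl (5S)-3-oxo-7-(triethylsilyloxy)-5-(triisopropylsilyloxy)non-8-enoate | C=CC(O[Si](CC)(CC)CC)C[C@H](O[Si](C(C)C)(C(C)C)C(C)C)CC(=O)CC(=O)OC | intermediate
15 | methyl (5S)-2-[(3Z)-3-methyl-5-(trityloxy)pent-3-enyl]-3-oxo-7-(triethylsilyloxy)-5-(triisopropylsilyloxy)non-8-enoate | C=CC(O[Si](CC)(CC)CC)C[C@H](O[Si](C(C)C)(C(C)C)C(C)C)CC(=O)C(CC/C(C)=C\COC(c1ccccc1)(c1ccccc1)c1ccccc1)C(=O)OC | intermediate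
16 | methyl (2E,5S)-2-[(3Z)-3-methyl-5-(trityloxy)pent-3-enyl]-3-(tosyloxy)-7-(triethylsilyloxy)-5-(triisopropylsilyloxy)nona-2,8-dienoate | C=CC(O[Si](CC)(CC)CC)C[C@H](O[Si](C(C)C)(C(C)C)C(C)C)C/C(OS(=O)(=O)c1ccc(C)cc1)=C(/CC/C(C)=C\COC(c1ccccc1)(c1ccccc1)c1ccccc1)C(=O)OC | intermediate
17 | methyl (2Z,5R)-3-methyl-2-[(3Z)-3-methyl-5-(trityloxy)pent-3-enyl]-7-(triethylsilyloxy)-5-(triisopropylsilyloxy)nona-2,8-dienoate | C=CC(O[Si](CC)(CC)CC)C[C@H](O[Si](C(C)C)(C(C)C)C(C)C)C/C(C)=C(/CC/C(C)=C\COC(c1ccccc1)(c1ccccc1)c1ccccc1)C(=O)OC | intermediate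
18 | (5R,7Z)-9-methoxy-7-methyl-8-[(3Z)-3-methyl-5-(trityloxy)pent-3-enyl]-3-(triethylsilyloxy)-5-(triisopropylsilyloxy)deca-1,7,9-triene | C=CC(O[Si](CC)(CC)CC)C[C@H](O[Si](C(C)C)(C(C)C)C(C)C)C/C(C)=C(/CC/C(C)=C\COC(c1ccccc1)(c1ccccc1)c1ccccc1)C(OC)=C | intermediate
19 | (5R,7Z)-9-methoxy-7-methyl-8-[(3Z)-3-methyl-5-(trityloxy)pent-3-enyl]-5-(triisopropylsilyloxy)deca-1,7,9-trien-3-ol | C=CC(O)C[C@H](O[Si](C(C)C)(C(C)C)C(C)C)C/C(C)=C(/CC/C(C)=C\COC(c1ccccc1)(c1ccccc1)c1ccccc1)C(OC)=C | intermediate
20 | (5R,7Z)-9-methoxy-7-methyl-8-[(3Z)-3-methyl-5-(trityloxy)pent-3-enyl]-5-(triisopropylsilyloxy)deca-1,7,9-trien-3-one | C=CC(=O)C[C@H](O[Si](C(C)C)(C(C)C)C(C)C)C/C(C)=C(/CC/C(C)=C\COC(c1ccccc1)(c1ccccc1)c1ccccc1)C(OC)=C | intermediate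
21 | cis-fused cycloadduct: 8-methoxy-2α-(triisopropylsilyloxy)-15-(trityloxy)-17,18,19-trinor-5β-labda-8,13Z-dien-4-one | C1(OC)CC[C@@H]2C(=O)C[C@H](O[Si](C(C)C)(C(C)C)C(C)C)C[C@]2(C)C=1CC/C(C)=C\COC(c1ccccc1)(c1ccccc1)c1ccccc1 | intermediate
22 | trans-fused ketone: 8-methoxy-2α-(triisopropylsilyloxy)-15-(trityloxy)-17,18,19-trinor-labda-8,13Z-dien-4-one (5α-H) | C1(OC)CC[C@H]2C(=O)C[C@H](O[Si](C(C)C)(C(C)C)C(C)C)C[C@]2(C)C=1CC/C(C)=C\COC(c1ccccc1)(c1ccccc1)c1ccccc1 | intermediate
23 | 8-methoxy-2α-(triisopropylsilyloxy)-15-(trityloxy)-17,18-dinor-labda-8,13Z-diene-19-nitrile (C4 epimers) | C1(OC)CC[C@H]2C(C#N)C[C@H](O[Si](C(C)C)(C(C)C)C(C)C)C[C@]2(C)C=1CC/C(C)=C\COC(c1ccccc1)(c1ccccc1)c1ccccc1 | intermediate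
24 | N-lithio ketene imine (lithiated nitrile) of 23 | C1(OC)CC[C@H]2C(=C=N[Li])C[C@H](O[Si](C(C)C)(C(C)C)C(C)C)C[C@]2(C)C=1CC/C(C)=C\COC(c1ccccc1)(c1ccccc1)c1ccccc1 | intermediate
25 | 8-methoxy-2α-(triisopropylsilyloxy)-15-(trityloxy)-17-nor-labda-8,13Z-diene-19-nitrile (4α-methyl, 4β-cyano) | C1(OC)CC[C@H]2[C@@](C)(C#N)C[C@H](O[Si](C(C)C)(C(C)C)C(C)C)C[C@]2(C)C=1CC/C(C)=C\COC(c1ccccc1)(c1ccccc1)c1ccccc1 | intermediate
26 | 8-methoxy-2α-(triisopropylsilyloxy)-15-(trityloxy)-17-nor-labda-8,13Z-dien-19-al | C1(OC)CC[C@H]2[C@@](C)(C=O)C[C@H](O[Si](C(C)C)(C(C)C)C(C)C)C[C@]2(C)C=1CC/C(C)=C\COC(c1ccccc1)(c1ccccc1)c1ccccc1 | intermediate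
27 | 8-methoxy-2α-(triisopropylsilyloxy)-15-(trityloxy)-17-nor-labda-8,13Z-dien-19-ol | C1(OC)CC[C@H]2[C@@](C)(CO)C[C@H](O[Si](C(C)C)(C(C)C)C(C)C)C[C@]2(C)C=1CC/C(C)=C\COC(c1ccccc1)(c1ccccc1)c1ccccc1 | intermediate
28 | 15,19-dihydroxy-2α-(triisopropylsilyloxy)-17-nor-labd-13Z-en-8-one | O=C1CC[C@H]2[C@@](C)(CO)C[C@H](O[Si](C(C)C)(C(C)C)C(C)C)C[C@]2(C)[C@H]1CC/C(C)=C\CO | intermediate
29 | 15,19-diacetoxy-2α-(triisopropylsilyloxy)-17-nor-labd-13Z-en-8-one | O=C1CC[C@H]2[C@@](C)(COC(C)=O)C[C@H](O[Si](C(C)C)(C(C)C)C(C)C)C[C@]2(C)[C@H]1CC/C(C)=C\COC(C)=O | intermediate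
30 | sodium Δ7-enolate of 29 | [Na+].[O-]C1=CC[C@H]2[C@@](C)(COC(C)=O)C[C@H](O[Si](C(C)C)(C(C)C)C(C)C)C[C@]2(C)[C@H]1CC/C(C)=C\COC(C)=O | intermediate
31 | 15,19-diacetoxy-7α-hydroxy-2α-(triisopropylsilyloxy)-17-nor-labd-13Z-en-8-one | O=C1[C@H](O)C[C@H]2[C@@](C)(COC(C)=O)C[C@H](O[Si](C(C)C)(C(C)C)C(C)C)C[C@]2(C)[C@H]1CC/C(C)=C\COC(C)=O | intermediate
32 | 15,19-diacetoxy-2α-(triisopropylsilyloxy)-labda-8(17),13Z-dien-7α-ol | C=C1[C@H](O)C[C@H]2[C@@](C)(COC(C)=O)C[C@H](O[Si](C(C)C)(C(C)C)C(C)C)C[C@]2(C)[C@H]1CC/C(C)=C\COC(C)=O | intermediate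
33 | 15,19-diacetoxy-labda-8(17),13Z-diene-2α,7α-diol | C=C1[C@H](O)C[C@H]2[C@@](C)(COC(C)=O)C[C@H](O)C[C@]2(C)[C@H]1CC/C(C)=C\COC(C)=O | target

**Step count and risks**

Total step count: 23. Longest linear sequence: 19 steps (8 to 33 through steps 5–23; the branch 1 to 7, steps 1–4, joins at step 9 and is equally long).

Steps most likely to fail:

Step 14. The cycloaddition at the fully substituted C10 terminus may be slow enough that a thermal [1,5]-hydrogen shift of the (Z)-diene or oligomerisation of the vinyl ketone competes, and a boat-like tether could erode the relay from C2 to C10. The fallback replaces the thermal cycloaddition by an anionic double Michael annulation. It sets out from 19: mild hydrolysis of the enol ether (oxalic acid on wet silica) would give the hydroxy methyl ketone F1, and Dess–Martin oxidation the bis-enone F2. LiHMDS in THF at −78 to 0 °C would form the kinetic C7 dienolate, which should close both rings by intramolecular double Michael addition (C7 to C6, then C5 to C10; the Z geometry again enforces cis fusion and the same relay) to give the regiodefined lithium C8 enolate F3. O-Methylation (dimethyl sulfate, DMPU) would bring the route back at 21.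

Step 15. With ring B still unsaturated the cis/trans equilibrium may not lie far enough on the trans side, and the flexible cis isomer may lose the C2 silyloxy group by E1cB elimination under base. The fallback uses kinetic protonation instead of equilibration. It sets out from 21 (or its mixture with 22): TMSCl, Et3N, DMF with heating would give the more substituted Δ4(5) trimethylsilyl enol ether F4, and MeLi would release the lithium enolate F5. Protonation at −78 °C with 2,6-di-tert-butylphenol, axial and anti to the angular methyl, should come back to the route at 22.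

Step 10. E/Z control may be lost in the O-sulfonylation of the doubly branched keto ester (a chelated enolate would give the Z-tosylate, or the product may isomerise), which would deliver the wrong diene geometry for step 14. The fallback builds the tetrasubstituted alkene by alkyne carbometalation and sets out from 10. Enantioselective propargylation (allenylboronic acid pinacol ester, chiral phosphoric acid catalyst) would give the homopropargylic alcohol F6, silylation (TIPSOTf, 2,6-lutidine) the silyl ether F7, and n-BuLi then methyl chloroformate the ynoate F8. syn-Carbocupration with Me2CuLi at −78 °C followed by iodine would give the iodo enoate F9, with iodide cis to the new methyl by mechanism. Negishi coupling of F9 with the alkylzinc iodide F10 (from 7, zinc dust, LiCl) would come back to the route at 17.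

Further compounds
F1 | step 14 | (5R,3Z)-6-hydroxy-4-methyl-3-[(3Z)-3-methyl-5-(trityloxy)pent-3-enyl]-8-... methyl ketone: (7Z)-3-hydroxy-7-methyl-8-[(3Z)-3-methyl-5-(trityloxy)pent-3-enyl]-5-(triisopropylsilyloxy)deca-1,7-dien-9-one | C=CC(O)C[C@H](O[Si](C(C)C)(C(C)C)C(C)C)C/C(C)=C(/CC/C(C)=C\COC(c1ccccc1)(c1ccccc1)c1ccccc1)C(C)=O
F2 | step 14 | (5R,7Z)-7-methyl-8-[(3Z)-3-methyl-5-(trityloxy)pent-3-enyl]-5-(triisopropylsilyloxy)deca-1,7-diene-3,9-dione | C=CC(=O)C[C@H](O[Si](C(C)C)(C(C)C)C(C)C)C/C(C)=C(/CC/C(C)=C\COC(c1ccccc1)(c1ccccc1)c1ccccc1)C(C)=O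
F3 | step 14 | lithium C8 enolate of the cis-fused 4,8-dione (O-lithio analogue of 21) | C1(O[Li])CC[C@@H]2C(=O)C[C@H](O[Si](C(C)C)(C(C)C)C(C)C)C[C@]2(C)C=1CC/C(C)=C\COC(c1ccccc1)(c1ccccc1)c1ccccc1
F4 | step 15 | Δ4(5) trimethylsilyl enol ether of 21/22 | C1(OC)CCC2=C(O[Si](C)(C)C)C[C@H](O[Si](C(C)C)(C(C)C)C(C)C)C[C@]2(C)C=1CC/C(C)=C\COC(c1ccccc1)(c1ccccc1)c1ccccc1
F5 | step 15 | lithium Δ4(5) enolate of 21/22 | C1(OC)CCC2=C(O[Li])C[C@H](O[Si](C(C)C)(C(C)C)C(C)C)C[C@]2(C)C=1CC/C(C)=C\COC(c1ccccc1)(c1ccccc1)c1ccccc1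
F6 | step 10 | (4R)-6-(triethylsilyloxy)oct-7-en-1-yn-4-ol | C=CC(O[Si](CC)(CC)CC)C[C@H](O)CC#C
F7 | step 10 | (4R)-6-(triethylsilyloxy)-4-(triisopropylsilyloxy)oct-7-en-1-yne | C=CC(O[Si](CC)(CC)CC)C[C@H](O[Si](C(C)C)(C(C)C)C(C)C)CC#C
F8 | step 10 | methyl (5R)-7-(triethylsilyloxy)-5-(triisopropylsilyloxy)non-8-en-2-ynoate | C=CC(O[Si](CC)(CC)CC)C[C@H](O[Si](C(C)C)(C(C)C)C(C)C)CC#CC(=O)OC
F9 | step 10 | methyl (5R)-2-iodo-3-methyl-7-(triethylsilyloxy)-5-(triisopropylsilyloxy)nona-2,8-dienoate (iodide cis to the C3 methyl) | C=CC(O[Si](CC)(CC)CC)C[C@H](O[Si](C(C)C)(C(C)C)C(C)C)C/C(C)=C(/I)C(=O)OC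
F10 | step 10 | [(Z)-3-methyl-5-(trityloxy)pent-3-enyl]zinc iodide | I[Zn]CC/C(C)=C\COC(c1ccccc1)(c1ccccc1)c1ccccc1
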